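**Retrosynthetic overview**

1. The strategy rests on ring B (C1''–C6''): its oxygen on C4'' is para to the biaryl bond C1''–C1' and its allyl group sits on the neighbouring C3'', which is the pattern a 5-aryl-2-pyrone and an allyl-substituted silyl ynol ether give after cycloaddition and loss of CO2.
2. Key disconnection: C2''–C3'' and C4''–C5'' of ring B, back to pyrone 14 and ynol ether 18; the last step only removes the two silyl groups.
3. Pyrone 14: C1'–C5(pyrone) bond by Suzuki coupling of boronate 12 with 5-bromo-2-pyrone 13; the ring A allyl group comes from a benzylic bromide and a vinyl Grignard reagent.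
4. The C4–O–C2' ether comes from SNAr of the C4 alkoxide of silylated cryptomeridiol 4 on tert-butyl 3-bromo-4-fluorobenzoate. A removable para ester activates the fluoride, because an allyl-bearing fluoroarene would be unreactive and would isomerise to the propenyl arene under the base. Alcohol 4 comes from β-eudesmol by silylation, α-face epoxidation and hydride opening.
5. Ring order: the decalin is taken from the chiral pool, ring A is bought, ring B is built last by [4+2] addition and retro-[4+2] loss of CO2.

Key step: step 11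

Remark: eudesmane numbering is used (C4 bears the ether oxygen, C10 the angular methyl, C7 the 2-oxyprop-2-yl group, α is the face opposite the C10 methyl); ring A (C1'–C6') is the arene on O–C4 and ring B (C1''–C6'') the phenol ring; natural β-eudesmol of the configuration drawn is assumed as the commercial source of C5, C7 and C10.

**Route**

Step 1
Reactants: 1 β-eudesmol
Product: 2 11-(triethylsilyloxy)eudesm-4(15)-ene
Conditions: Et3SiOTf, 2,6-lutidine, CH2Cl2, −78 → 0 °C
Reagents that add atoms: triethylsilyl trifluoromethanesulfonate, CC[Si](CC)(CC)OS(=O)(=O)C(F)(F)F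
Why: Silylation of a tertiary alcohol with a silyl triflate and a hindered base; the C11 hydroxyl is the only one present, so it is masked before the C4 hydroxyl is created, and the buffered medium leaves the exocyclic alkene untouched.

Step 2
Reactants: 2 11-(triethylsilyloxy)eudesm-4(15)-ene
Product: 3 4α,15-epoxy-11-(triethylsilyloxy)eudesmane
Conditions: mCPBA, NaHCO3, CH2Cl2, 0 °C
Reagents that add atoms: 3-chloroperoxybenzoic acid, O=C(OO)c1cccc(Cl)c1
Why: Prilezhaev epoxidation in which the peracid should approach the C4=C15 bond from the α (equatorial) face, since the β (axial) path is blocked by the syn-axial C10 methyl, so the oxygen is placed α at C4; any minor β-epoxide is removed by chromatography here or after step 3.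

Step 3
Reactants: 3 4α,15-epoxy-11-(triethylsilyloxy)eudesmane
Product: 4 11-(triethylsilyloxy)eudesman-4α-ol (11-O-triethylsilyl cryptomeridiol)
Conditions: LiAlH4, THF, 0 → 40 °C
Reagents that add atoms: none
Why: SN2 opening of the 2,2-disubstituted epoxide by hydride at the primary C15, which turns C15 into the 4β-methyl group and leaves the C4–O bond, and therefore the 4α-oxygen configuration, untouched; the tertiary silyl ether is inert to the hydride.

Step 4
Reactants: 4 11-(triethylsilyloxy)eudesman-4α-ol; 5 tert-butyl 3-bromo-4-fluorobenzoate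
Product: 7 tert-butyl 3-bromo-4-[11-(triethylsilyloxy)eudesman-4α-yloxy]benzoate, via potassium alkoxide 6 (not isolated)
Conditions: KH, 18-crown-6, THF, 0 °C → rt; then 5, DMF, rt → 60 °C
Reagents that add atoms: none
Why: SNAr by addition–elimination, in which alkoxide 6 attacks the fluorine-bearing carbon para to the ester and ortho to bromine and the Meisenheimer intermediate expels fluoride; the tert-butyl ester resists acyl attack by the hindered alkoxide, and the C4–O bond is never broken, so the 4α configuration is retained.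

Step 5
Reactants: 7 tert-butyl 3-bromo-4-[11-(triethylsilyloxy)eudesman-4α-yloxy]benzoate
Product: 8 {3-bromo-4-[11-(triethylsilyloxy)eudesman-4α-yloxy]phenyl}methanol
Conditions: i-Bu2AlH, CH2Cl2, −78 → 0 °C; aq. potassium sodium tartrate
Reagents that add atoms: none
Why: Hydride reduction of the ester to the benzylic alcohol; the aluminium hydride does not touch the aryl bromide, the silyl ether or the tertiary alkyl aryl ether.

Step 6
Reactants: 8 {3-bromo-4-[11-(triethylsilyloxy)eudesman-4α-yloxy]phenyl}methanol
Product: 9 4α-[2-bromo-4-(bromomethyl)phenoxy]-11-(triethylsilyloxy)eudesmane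
Conditions: CBr4, PPh3, 2,6-lutidine, CH2Cl2, 0 °C
Reagents that add atoms: carbon tetrabromide, BrC(Br)(Br)Br
Why: Appel bromination of a primary benzylic alcohol under near-neutral conditions, which spare the acid-labile tertiary alkyl aryl ether; the bromide is filtered through a short pad and used at once because para-alkoxybenzyl bromides ionise easily.

Step 7
Reactants: 9 4α-[2-bromo-4-(bromomethyl)phenoxy]-11-(triethylsilyloxy)eudesmane
Product: 10 4α-(4-allyl-2-bromophenoxy)-11-(triethylsilyloxy)eudesmane
Conditions: CH2=CHMgBr, CuI (10 mol %), THF, −30 → 0 °C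
Reagents that add atoms: vinylmagnesium bromide, C=C[Mg]Br
Why: Copper-catalysed Kumada-type coupling of a benzylic bromide with a vinyl Grignard reagent, which builds the allyl group with its terminal double bond fixed in place; the aryl C–Br bond does not react with the organocopper or the Grignard reagent at this temperature.

Step 8
Reactants: 10 4α-(4-allyl-2-bromophenoxy)-11-(triethylsilyloxy)eudesmane
Product: 12 2-{5-allyl-2-[11-(triethylsilyloxy)eudesman-4α-yloxy]phenyl}-4,4,5,5-tetramethyl-1,3,2-dioxaborolane, via aryllithium 11 (not isolated)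
Conditions: n-BuLi, THF, −78 °C; then i-PrOBpin, −78 °C → rt
Reagents that add atoms: 2-isopropoxy-4,4,5,5-tetramethyl-1,3,2-dioxaborolane, CC(C)OB1OC(C)(C)C(C)(C)O1
Why: Bromine–lithium exchange is much faster at −78 °C than deprotonation of the benzylic allylic CH2, the ortho oxygen stabilises aryllithium 11, and the borate ester traps it; no palladium hydride is present that could move the allyl double bond.

Step 9
Reactants: 12 2-{5-allyl-2-[11-(triethylsilyloxy)eudesman-4α-yloxy]phenyl}-4,4,5,5-tetramethyl-1,3,2-dioxaborolane; 13 5-bromo-2H-pyran-2-one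
Product: 14 5-{5-allyl-2-[11-(triethylsilyloxy)eudesman-4α-yloxy]phenyl}-2H-pyran-2-one
Conditions: Pd(OAc)2, SPhos, K3PO4, THF/H2O, 50 °C
Reagents that add atoms: none
Why: Suzuki–Miyaura coupling at the vinylic C5–Br bond of the bromopyrone, a known coupling site; a bulky biarylphosphine is chosen for the ortho-hindered boronate, and a mild phosphate base at moderate temperature to protect the lactone.

Step 10
Reactants: 15 pent-1-en-4-yne
Product: 18 triisopropyl(pent-4-en-1-yn-1-yloxy)silane, via lithium acetylide 16 (not isolated), via lithium ynolate 17 (not isolated)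
Conditions: n-BuLi, THF, −78 °C; then LiOOt-Bu (from t-BuOOH and LiN(SiMe3)2), THF, −78 → 0 °C; then i-Pr3SiOTf, −78 → 0 °C
Reagents that add atoms: tert-butyl hydroperoxide, CC(C)(C)OO; triisopropylsilyl trifluoromethanesulfonate, CC(C)[Si](OS(=O)(=O)C(F)(F)F)(C(C)C)C(C)C
Why: The terminal alkyne C–H is the most acidic site, so acetylide 16 forms without touching the doubly activated CH2; the acetylide takes an oxygen atom from the lithium peroxide to give ynolate 17, and the bulky silyl triflate traps it on oxygen, a known route from 1-alkynes to triisopropylsilyl ynol ethers.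

Step 11
Reactants: 14 5-{5-allyl-2-[11-(triethylsilyloxy)eudesman-4α-yloxy]phenyl}-2H-pyran-2-one; 18 triisopropyl(pent-4-en-1-yn-1-yloxy)silane
Product: 20 4α-{[5,3'-diallyl-4'-(triisopropylsilyloxy)biphenyl-2-yl]oxy}-11-(triethylsilyloxy)eudesmane, via bicyclic lactone 19 (not isolated)
Conditions: 18 (3 equiv), toluene (0.5 M), base-washed sealed tube, 120 °C
Reagents that add atoms: none
Why: The electron-rich ynol ether adds across C3 and C6 of the 2-pyrone in a polarised, asynchronous [4+2] cycloaddition, its nucleophilic allyl-bearing carbon bonding to the electrophilic C6 and its silyloxy-bearing carbon to C3, and the resulting 2-oxabicyclo[2.2.2]octadienone 19 loses CO2 by retro-[4+2] cycloreversion under the same heating. The closest known reaction type is the Diels–Alder and decarboxylation benzannulation of 2-pyrones with heteroatom-substituted alkynes (ynamines, alkoxy- and silyloxyalkynes), which gives anilines and aryl ethers. Ring B is closed by this intermolecular [4+2] addition, which forms C2''–C3'' and C4''–C5'' in one event, and is aromatised when the lactone bridge is expelled. No stereocentre is created in the product: the two bridgehead centres of 19 are transient, and the four eudesmane centres are remote and untouched. The only selectivity needed is regiochemistry, which should follow from the matched polarisation of the ynol ether (allyl-bearing carbon nucleophilic) and of the pyrone (C6 the vinylogous acyl terminus), with C3 and C6 both unsubstituted so that no steric bias opposes it. Neutral heating at high concentration should leave the two allyl groups, the tertiary alkyl aryl ether and both silyl ethers intact, and favours the bimolecular addition over unimolecular silyl migration in 18.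

Step 12
Reactants: 20 4α-{[5,3'-diallyl-4'-(triisopropylsilyloxy)biphenyl-2-yl]oxy}-11-(triethylsilyloxy)eudesmane
Product: 21 CNP0219722.1 (4α-[(5,3'-diallyl-4'-hydroxybiphenyl-2-yl)oxy]eudesman-11-ol)
Conditions: Bu4NF, THF, 0 → 45 °C; aq. NH4Cl
Reagents that add atoms: none
Why: Fluoride attacks silicon, so the aryl silyl ether should leave first as the phenoxide and the tertiary triethylsilyl ether on gentle warming; the basic medium spares the acid-labile tertiary alkyl aryl ether and touches no stereocentre.

**Compound list**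

1 | β-eudesmol (5α-H, 7β-side chain, 10β-methyl) | C=C1CCC[C@]2(C)CC[C@@H](C(C)(C)O)C[C@H]21 | starting material
2 | 11-(triethylsilyloxy)eudesm-4(15)-ene | C=C1CCC[C@]2(C)CC[C@@H](C(C)(C)O[Si](CC)(CC)CC)C[C@H]21 | intermediate
3 | 4α,15-epoxy-11-(triethylsilyloxy)eudesmane (epoxide oxygen α at C4) | O1[C@]2(C1)CCC[C@]3(C)CC[C@@H](C(C)(C)O[Si](CC)(CC)CC)C[C@H]32 | intermediate
4 | 11-(triethylsilyloxy)eudesman-4α-ol (4α-OH, 4β-methyl) | O[C@]1(C)CCC[C@]2(C)CC[C@@H](C(C)(C)O[Si](CC)(CC)CC)C[C@H]21 | intermediate
5 | tert-butyl 3-bromo-4-fluorobenzoate | CC(C)(C)OC(=O)c1ccc(F)c(Br)c1 | starting material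
6 | potassium 11-(triethylsilyloxy)eudesman-4α-olate | [K+].[O-][C@]1(C)CCC[C@]2(C)CC[C@@H](C(C)(C)O[Si](CC)(CC)CC)C[C@H]21 | intermediate (not isolated)
7 | tert-butyl 3-bromo-4-[11-(triethylsilyloxy)eudesman-4α-yloxy]benzoate | CC(C)(C)OC(=O)c1ccc(O[C@]2(C)CCC[C@]3(C)CC[C@@H](C(C)(C)O[Si](CC)(CC)CC)C[C@H]32)c(Br)c1 | intermediate
8 | {3-bromo-4-[11-(triethylsilyloxy)eudesman-4α-yloxy]phenyl}methanol | OCc1ccc(O[C@]2(C)CCC[C@]3(C)CC[C@@H](C(C)(C)O[Si](CC)(CC)CC)C[C@H]32)c(Br)c1 | intermediate
9 | 4α-[2-bromo-4-(bromomethyl)phenoxy]-11-(triethylsilyloxy)eudesmane | BrCc1ccc(O[C@]2(C)CCC[C@]3(C)CC[C@@H](C(C)(C)O[Si](CC)(CC)CC)C[C@H]32)c(Br)c1 | intermediate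
10 | 4α-(4-allyl-2-bromophenoxy)-11-(triethylsilyloxy)eudesmane | C=CCc1ccc(O[C@]2(C)CCC[C@]3(C)CC[C@@H](C(C)(C)O[Si](CC)(CC)CC)C[C@H]32)c(Br)c1 | intermediate
11 | {5-allyl-2-[11-(triethylsilyloxy)eudesman-4α-yloxy]phenyl}lithium | C=CCc1ccc(O[C@]2(C)CCC[C@]3(C)CC[C@@H](C(C)(C)O[Si](CC)(CC)CC)C[C@H]32)c([Li])c1 | intermediate (not isolated)
12 | 2-{5-allyl-2-[11-(triethylsilyloxy)eudesman-4α-yloxy]phenyl}-4,4,5,5-tetramethyl-1,3,2-dioxaborolane | C=CCc1ccc(O[C@]2(C)CCC[C@]3(C)CC[C@@H](C(C)(C)O[Si](CC)(CC)CC)C[C@H]32)c(B2OC(C)(C)C(C)(C)O2)c1 | intermediate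
13 | 5-bromo-2H-pyran-2-one | O=C1C=CC(Br)=CO1 | starting material
14 | 5-{5-allyl-2-[11-(triethylsilyloxy)eudesman-4α-yloxy]phenyl}-2H-pyran-2-one | C=CCc1ccc(O[C@]2(C)CCC[C@]3(C)CC[C@@H](C(C)(C)O[Si](CC)(CC)CC)C[C@H]32)c(C2=COC(=O)C=C2)c1 | intermediate (key-step precursor)
15 | pent-1-en-4-yne | C=CCC#C | starting material
16 | lithium pent-4-en-1-yn-1-ide | C=CCC#C[Li] | intermediate (not isolated)
17 | lithium pent-4-en-1-yn-1-olate | C=CCC#C[O-].[Li+] | intermediate (not isolated)
18 | triisopropyl(pent-4-en-1-yn-1-yloxy)silane | C=CCC#CO[Si](C(C)C)(C(C)C)C(C)C | intermediate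
19 | 7-allyl-6-{5-allyl-2-[11-(triethylsilyloxy)eudesman-4α-yloxy]phenyl}-8-(triisopropylsilyloxy)-2-oxabicyclo[2.2.2]octa-5,7-dien-3-one (both bridgehead configurations; these centres are lost on aromatisation) | C=CCc1ccc(O[C@]2(C)CCC[C@]3(C)CC[C@@H](C(C)(C)O[Si](CC)(CC)CC)C[C@H]32)c(C2=CC3C(=O)OC2C(CC=C)=C3O[Si](C(C)C)(C(C)C)C(C)C)c1 | intermediate (not isolated)
20 | 4α-{[5,3'-diallyl-4'-(triisopropylsilyloxy)biphenyl-2-yl]oxy}-11-(triethylsilyloxy)eudesmane | C=CCc1ccc(O[C@]2(C)CCC[C@]3(C)CC[C@@H](C(C)(C)O[Si](CC)(CC)CC)C[C@H]32)c(-c2ccc(O[Si](C(C)C)(C(C)C)C(C)C)c(CC=C)c2)c1 | intermediate (key-step product)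
21 | CNP0219722.1, 4α-[(5,3'-diallyl-4'-hydroxybiphenyl-2-yl)oxy]eudesman-11-ol | C=CCc1ccc(O[C@]2(C)CCC[C@]3(C)CC[C@@H](C(C)(C)O)C[C@H]32)c(-c2ccc(O)c(CC=C)c2)c1 | target

**Step count**

Total: 12 steps. Longest linear sequence: 11 steps (steps 1–9, 11 and 12); step 10 is a one-step side branch.

**Steps most likely to fail**

1. Step 11 (key step). The pyrone carries no electron-withdrawing group, so the cycloaddition may be slow. In that case thermal 1,3-migration of silicon in 18 to the silylketene, and its oligomerisation, could consume the ynol ether first; partial loss of regiocontrol is also possible. The fallback sets out from boronate 12 and comes back at 20. Commercial 2-allyl-4-bromophenol is silylated (i-Pr3SiCl, imidazole, DMF) to (2-allyl-4-bromophenoxy)triisopropylsilane F1. F1 is joined to 12 by Suzuki–Miyaura coupling (Pd(OAc)2, SPhos, K3PO4, toluene/H2O, 80 °C), which forms the C1'–C1'' bond and gives 20 directly; ring B is then bought instead of built.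

2. Step 4. Attack of the hindered C4 alkoxide on the ortho-brominated fluoroarene may be slow, and on forcing, base-mediated cleavage of the ester or loss of the silyl group could take over. The fallback sets out from alcohol 4 and comes back at 10. Alkoxide 6 is captured by the far more electrophilic 2-bromo-1-fluoro-4-nitrobenzene (THF, 0 °C) to give 4α-(2-bromo-4-nitrophenoxy)-11-(triethylsilyloxy)eudesmane F2. Fe and NH4Cl in EtOH/H2O reduce the nitro group to 3-bromo-4-[11-(triethylsilyloxy)eudesman-4α-yloxy]aniline F3. Non-aqueous diazotisation and iodination (t-BuONO, CH2I2, MeCN) give 4α-(2-bromo-4-iodophenoxy)-11-(triethylsilyloxy)eudesmane F4. Stille coupling with allyltributylstannane at the C–I bond (Pd(PPh3)4, toluene, 90 °C) then gives 10, the hindered C–Br bond staying intact.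

3. Step 9. Aqueous base may open the pyrone ring, and protodeboronation of the hindered, electron-rich boronate may compete with transmetalation. The fallback sets out from bromide 10 and comes back at 14. Bromine–lithium exchange as in step 8 (via 11) and capture with Me3SnCl give {5-allyl-2-[11-(triethylsilyloxy)eudesman-4α-yloxy]phenyl}trimethylstannane F5. F5 undergoes base-free Stille coupling with 13 (Pd(PPh3)4, CuI, DMF, 60 °C) to give 14.

**Further compounds**

F1 | step 11 | (2-allyl-4-bromophenoxy)triisopropylsilane | C=CCc1cc(Br)ccc1O[Si](C(C)C)(C(C)C)C(C)C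
F2 | step 4 | 4α-(2-bromo-4-nitrophenoxy)-11-(triethylsilyloxy)eudesmane | O=[N+]([O-])c1ccc(O[C@]2(C)CCC[C@]3(C)CC[C@@H](C(C)(C)O[Si](CC)(CC)CC)C[C@H]32)c(Br)c1
F3 | step 4 | 3-bromo-4-[11-(triethylsilyloxy)eudesman-4α-yloxy]aniline | Nc1ccc(O[C@]2(C)CCC[C@]3(C)CC[C@@H](C(C)(C)O[Si](CC)(CC)CC)C[C@H]32)c(Br)c1
F4 | step 4 | 4α-(2-bromo-4-iodophenoxy)-11-(triethylsilyloxy)eudesmane | Ic1ccc(O[C@]2(C)CCC[C@]3(C)CC[C@@H](C(C)(C)O[Si](CC)(CC)CC)C[C@H]32)c(Br)c1
F5 | step 9 | {5-allyl-2-[11-(triethylsilyloxy)eudesman-4α-yloxy]phenyl}trimethylstannane | C=CCc1ccc(O[C@]2(C)CCC[C@]3(C)CC[C@@H](C(C)(C)O[Si](CC)(CC)CC)C[C@H]32)c([Sn](C)(C)C)c1
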